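**Plan**

- Enabling feature: in the piperidine ring, C3 (ester oxygen) and C4 (bonded to chromone C8) are adjacent cis stereocentres. C2–C3 maps onto an alpha-oxy acyl unit and N1–C6–C5–C4 onto a cinnamaldehyde-derived 1-azadiene.
- Retrosynthetic cuts, in order: the C3–O veratroyl ester; the pyranone ring of the chromone (O1–C2, C2–C3, C4–C4a); N–CH3; the piperidine ring at C3–C4 and N1–C2; the azadiene C=N and the aryl–C4 bond.
- Forward: 1,3,5-trimethoxybenzene is extended to the enal and the N-sulfonyl azadiene, a carbene-catalysed [4+2] annulation closes the six-membered nitrogen ring, and the lactam is trimmed to the cis N-methylpiperidinol.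
- The chromone ring is then built on the aryl group (C-acetylation, Claisen condensation, cyclodehydration) and the phenols are freed. The ester is placed last: the acidic 7-OH is acylated first and serves as a mask, the C3' alcohol is acylated next, and the aryl ester is removed by methanolysis.
- Both stereocentres arise in the annulation (cis from the endo approach, absolute sense from the chiral triazolium salt); no later step touches C3 or C4.

Key step: step 3

Assumption: the (5aR,10bS) antipode of the aminoindanol triazolium salt is taken to give the 3S,4R lactam, by analogy with related enolate cycloadditions; if the sense of induction is opposite, the equally available (5aS,10bR) salt is used and nothing else changes.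

**Route**

Step 1
Reactants: 1 1,3,5-trimethoxybenzene; 2 (E)-3-(dimethylamino)prop-2-enal
Product: 4 (E)-3-(2,4,6-trimethoxyphenyl)prop-2-enal, via propeniminium chloride 3 (not isolated)
Conditions: POCl3, CH2Cl2, 0 °C to 40 °C; then aq. NaOAc, rt
Reagents that add atoms: water, O
Why: Vinylogous Vilsmeier–Haack formylation, in which POCl3 turns 2 into a 3-chloropropeniminium electrophile that the strongly activated arene attacks once at its only kind of free position, and hydrolysis of iminium salt 3 should give the thermodynamically preferred E-enal.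

Step 2
Reactants: 4 (E)-3-(2,4,6-trimethoxyphenyl)prop-2-enal; 5 4-methylbenzenesulfonamide
Product: 6 N-[(1E,2E)-3-(2,4,6-trimethoxyphenyl)prop-2-en-1-ylidene]-4-methylbenzenesulfonamide
Conditions: Ti(OEt)4 (2 equiv), CH2Cl2, 40 °C
Reagents that add atoms: none
Why: Dehydrative condensation of a sulfonamide with an aldehyde, with Ti(OEt)4 as Lewis acid and water scavenger; the fully conjugated E,E-1-azadiene is the thermodynamic product.

Step 3
Reactants: 6 N-[(1E,2E)-3-(2,4,6-trimethoxyphenyl)prop-2-en-1-ylidene]-4-methylbenzenesulfonamide; 7 2-(benzyloxy)acetyl chloride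
Product: 10 (3S,4R)-3-(benzyloxy)-1-(4-methylbenzenesulfonyl)-4-(2,4,6-trimethoxyphenyl)-3,4-dihydropyridin-2(1H)-one, via benzyloxyketene 8 (not isolated), via azolium enolate 9 (not isolated)
Conditions: (5aR,10bS)-2-mesityl-5a,10b-dihydro-4H,6H-indeno[2,1-b][1,2,4]triazolo[4,3-d][1,4]oxazin-2-ium chloride (10 mol %), iPr2NEt (2.5 equiv), 7 added slowly, toluene, 4 Å MS, 0 °C
Reagents that add atoms: none
Why: iPr2NEt converts 7 into benzyloxyketene 8, the triazolylidene adds to its central carbon anti to the benzyloxy group to give the Z-azolium enolate 9, and 9 bonds through its alpha-carbon to C4 of the azadiene while the sulfonamide nitrogen acylates on the azolium carbonyl (N1–C2), which releases the carbene. The closest known reaction type is the N-heterocyclic-carbene-catalysed inverse-electron-demand azadiene Diels–Alder reaction of azolium enolates (from enals, alpha-chloroaldehydes or ketenes) with N-sulfonyl 1-azadienes, which delivers cis-3,4-disubstituted 3,4-dihydropyridin-2-ones. The dihydropyridinone ring closes in a [4+2] mode, concerted but asynchronous or, in the stepwise limit, conjugate addition followed by 6-exo-trig N-acylation. C3 and C4 are created together: their cis relationship comes from the endo approach of the Z-enolate to the s-cis azadiene, and their absolute configuration from the aminoindane backbone of the catalyst, which blocks one face of the enolate. The step needs 1,4- over 1,2-addition (no Staudinger beta-lactam), cis over trans and no epimerisation at C3. The unsubstituted C5–C6 unit lets the E,E-azadiene reach the s-cis geometry, the sulfonyl group keeps C4 electrophilic despite the donor aryl group, slow addition of 7 keeps free ketene scarce, and the hindered amine at 0 °C is too weak to equilibrate the imide alpha-centre.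

Step 4
Reactants: 10 (3S,4R)-3-(benzyloxy)-1-(4-methylbenzenesulfonyl)-4-(2,4,6-trimethoxyphenyl)-3,4-dihydropyridin-2(1H)-one
Product: 11 (3S,4R)-3-(benzyloxy)-4-(2,4,6-trimethoxyphenyl)-3,4-dihydropyridin-2(1H)-one
Conditions: SmI2 (2.5 equiv), THF, −78 °C; then aq. NH4Cl
Reagents that add atoms: none
Why: Reductive desulfonylation, in which single-electron transfer from SmI2 to the N-acyl sulfonamide breaks the N–S bond to the lactam anion and sulfinate faster than the enamide or the alpha-benzyloxy carbonyl unit can react at −78 °C, and the non-basic medium leaves C3 untouched.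

Step 5
Reactants: 11 (3S,4R)-3-(benzyloxy)-4-(2,4,6-trimethoxyphenyl)-3,4-dihydropyridin-2(1H)-one
Product: 12 (3S,4R)-3-hydroxy-4-(2,4,6-trimethoxyphenyl)piperidin-2-one
Conditions: H2 (1 atm), Pd(OH)2 on carbon, MeOH/EtOAc, rt
Reagents that add atoms: none
Why: Heterogeneous catalytic hydrogenation should saturate the C5=C6 enamide bond and hydrogenolyse the O-benzyl ether in one operation, without forming a new stereocentre or exposing C3 to base.

Step 6
Reactants: 12 (3S,4R)-3-hydroxy-4-(2,4,6-trimethoxyphenyl)piperidin-2-one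
Product: 13 (3S,4R)-4-(2,4,6-trimethoxyphenyl)piperidin-3-ol
Conditions: LiAlH4 (5 equiv), THF, reflux; then H2O, aq. NaOH
Reagents that add atoms: none
Why: LiAlH4 reduction of a secondary lactam to the cyclic amine through the hemiaminal aluminate and the imine, under which the C3 alkoxide and the C4 benzylic centre are not epimerisable.

Step 7
Reactants: 13 (3S,4R)-4-(2,4,6-trimethoxyphenyl)piperidin-3-ol
Product: 14 (3S,4R)-1-methyl-4-(2,4,6-trimethoxyphenyl)piperidin-3-ol
Conditions: 37% aq. HCHO, H2 (1 atm), Pd on carbon (10 wt% Pd), MeOH, rt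
Reagents that add atoms: formaldehyde, C=O
Why: Reductive amination, in which formaldehyde condenses with the secondary amine to the iminium ion (or the fused oxazolidine in equilibrium with it) and hydrogenation gives the N-methyl amine without O-alkylation.

Step 8
Reactants: 14 (3S,4R)-1-methyl-4-(2,4,6-trimethoxyphenyl)piperidin-3-ol
Product: 16 1-{2-hydroxy-3-[(3S,4R)-3-hydroxy-1-methylpiperidin-4-yl]-4,6-dimethoxyphenyl}ethan-1-one, via O-acetyl ketone 15 (not isolated)
Conditions: Ac2O, BF3·OEt2 (excess), CH2Cl2, 0 °C to rt; then aq. NaOH, MeOH, rt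
Reagents that add atoms: acetic anhydride, CC(=O)OC(C)=O
Why: Friedel–Crafts C-acetylation of the free position of the trialkoxyarene, after which the difluoroboron chelate of the new ketone cleaves the more crowded flanking methoxy group (the one between acetyl and piperidinyl) and aqueous NaOH removes the O-acetate of 15.

Step 9
Reactants: 16 1-{2-hydroxy-3-[(3S,4R)-3-hydroxy-1-methylpiperidin-4-yl]-4,6-dimethoxyphenyl}ethan-1-one
Product: 18 8-[(3S,4R)-3-hydroxy-1-methylpiperidin-4-yl]-5,7-dimethoxy-2-methyl-4H-chromen-4-one, via 1,3-diketone 17 (not isolated)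
Conditions: NaH (5 equiv), EtOAc, THF, reflux; then conc. HCl, MeOH, 60 °C
Reagents that add atoms: ethyl acetate, CCOC(C)=O
Why: Crossed Claisen condensation of the methyl ketone enolate with ethyl acetate gives diketone 17, and acid-catalysed cyclodehydration by the ortho-phenol (6-exo-trig addition, then loss of water) closes the 2-methylchromone ring while acidic methanol cleaves any acetate picked up at the C3' oxygen.

Step 10
Reactants: 18 8-[(3S,4R)-3-hydroxy-1-methylpiperidin-4-yl]-5,7-dimethoxy-2-methyl-4H-chromen-4-one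
Product: 19 rohitukine, 5,7-dihydroxy-8-[(3S,4R)-3-hydroxy-1-methylpiperidin-4-yl]-2-methyl-4H-chromen-4-one
Conditions: pyridine hydrochloride (melt), 180 °C
Reagents that add atoms: none
Why: Nucleophilic O-demethylation of both aryl methyl ethers by chloride in molten pyridinium chloride (protonation, then SN2 at methyl), which the chromone, the protonated tertiary amine and the secondary alcohol should tolerate.

Step 11
Reactants: 19 rohitukine; 20 3,4-dimethoxybenzoyl chloride
Product: 21 5-hydroxy-8-[(3S,4R)-3-hydroxy-1-methylpiperidin-4-yl]-2-methyl-4-oxo-4H-chromen-7-yl 3,4-dimethoxybenzoate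
Conditions: 20 (1.05 equiv), Et3N (2 equiv), CH2Cl2/DMF, 0 °C; neutral aqueous work-up
Reagents that add atoms: none
Why: Chemoselective O-acylation of a phenoxide, since Et3N deprotonates only the acidic 7-OH (para-conjugated to the pyranone carbonyl), which should take up one equivalent of the aroyl chloride far faster than the chelated 5-OH or the hindered C3' alcohol; the resulting aryl ester masks the phenol with the same acyl group as the final ester, so a later O7-to-O3' acyl shift would be harmless, and 21, unlike zwitterionic 19, dissolves in CH2Cl2.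

Step 12
Reactants: 21 5-hydroxy-8-[(3S,4R)-3-hydroxy-1-methylpiperidin-4-yl]-2-methyl-4-oxo-4H-chromen-7-yl 3,4-dimethoxybenzoate; 20 3,4-dimethoxybenzoyl chloride
Product: 23 chrotacumine D, via bis-veratrate 22 (not isolated)
Conditions: 20 (1.5 equiv), Et3N (3 equiv), 4-(dimethylamino)pyridine (0.5 equiv), CH2Cl2, 0 °C to rt; then MeOH, K2CO3, 0 °C
Reagents that add atoms: none
Why: Nucleophile-catalysed acylation of the secondary alcohol through the acylpyridinium ion gives bis-ester 22, and carbonate-mediated methanolysis at 0 °C should then cleave only the aryl ester (its leaving phenoxide is far better than an alkoxide), which also removes any ester formed at the chelated 5-OH and leaves the hindered C3' veratrate of the electron-rich acid in place.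

**Compound list**

1 | 1,3,5-trimethoxybenzene | COc1cc(OC)cc(OC)c1 | starting material
2 | (E)-3-(dimethylamino)prop-2-enal | CN(C)/C=C/C=O | starting material
3 | (E)-N,N-dimethyl-3-(2,4,6-trimethoxyphenyl)prop-2-en-1-iminium chloride | COc1cc(OC)c(/C=C/C=[N+](C)C)c(OC)c1.[Cl-] | intermediate
4 | (E)-3-(2,4,6-trimethoxyphenyl)prop-2-enal | COc1cc(OC)c(/C=C/C=O)c(OC)c1 | intermediate
5 | 4-methylbenzenesulfonamide | Cc1ccc(cc1)S(N)(=O)=O | starting material
6 | N-[(1E,2E)-3-(2,4,6-trimethoxyphenyl)prop-2-en-1-ylidene]-4-methylbenzenesulfonamide | Cc1ccc(cc1)S(=O)(=O)/N=C/C=C/c1c(OC)cc(OC)cc1OC | intermediate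
7 | 2-(benzyloxy)acetyl chloride | O=C(Cl)COCc1ccccc1 | starting material
8 | benzyloxyketene, 2-(benzyloxy)ethen-1-one | O=C=COCc1ccccc1 | intermediate
9 | (Z)-2-(benzyloxy)-1-[(5aR,10bS)-2-mesityl-5a,10b-dihydro-4H,6H-indeno[2,1-b][1,2,4]triazolo[4,3-d][1,4]oxazin-2-ium-1-yl]ethen-1-olate (azolium enolate) | Cc1cc(C)c(c(C)c1)-[n+]1nc2CO[C@@H]3Cc4ccccc4[C@@H]3n2c1/C([O-])=C/OCc1ccccc1 | intermediate
10 | (3S,4R)-3-(benzyloxy)-1-(4-methylbenzenesulfonyl)-4-(2,4,6-trimethoxyphenyl)-3,4-dihydropyridin-2(1H)-one | c1ccccc1CO[C@@H]1C(=O)N(S(=O)(=O)c2ccc(C)cc2)C=C[C@@H]1c1c(OC)cc(OC)cc1OC | intermediate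
11 | (3S,4R)-3-(benzyloxy)-4-(2,4,6-trimethoxyphenyl)-3,4-dihydropyridin-2(1H)-one | c1ccccc1CO[C@@H]1C(=O)NC=C[C@@H]1c1c(OC)cc(OC)cc1OC | intermediate
12 | (3S,4R)-3-hydroxy-4-(2,4,6-trimethoxyphenyl)piperidin-2-one | O[C@@H]1C(=O)NCC[C@@H]1c1c(OC)cc(OC)cc1OC | intermediate
13 | (3S,4R)-4-(2,4,6-trimethoxyphenyl)piperidin-3-ol | O[C@@H]1CNCC[C@@H]1c1c(OC)cc(OC)cc1OC | intermediate
14 | (3S,4R)-1-methyl-4-(2,4,6-trimethoxyphenyl)piperidin-3-ol | O[C@@H]1CN(C)CC[C@@H]1c1c(OC)cc(OC)cc1OC | intermediate
15 | (3S,4R)-4-(3-acetyl-2-hydroxy-4,6-dimethoxyphenyl)-1-methylpiperidin-3-yl acetate | CC(=O)O[C@@H]1CN(C)CC[C@@H]1c1c(O)c(C(C)=O)c(OC)cc1OC | intermediate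
16 | 1-{2-hydroxy-3-[(3S,4R)-3-hydroxy-1-methylpiperidin-4-yl]-4,6-dimethoxyphenyl}ethan-1-one | O[C@@H]1CN(C)CC[C@@H]1c1c(O)c(C(C)=O)c(OC)cc1OC | intermediate
17 | 1-{2-hydroxy-3-[(3S,4R)-3-hydroxy-1-methylpiperidin-4-yl]-4,6-dimethoxyphenyl}butane-1,3-dione | O[C@@H]1CN(C)CC[C@@H]1c1c(O)c(C(=O)CC(C)=O)c(OC)cc1OC | intermediate
18 | 8-[(3S,4R)-3-hydroxy-1-methylpiperidin-4-yl]-5,7-dimethoxy-2-methyl-4H-chromen-4-one | O[C@@H]1CN(C)CC[C@@H]1c1c(OC)cc(OC)c2c(=O)cc(C)oc12 | intermediate
19 | rohitukine, 5,7-dihydroxy-8-[(3S,4R)-3-hydroxy-1-methylpiperidin-4-yl]-2-methyl-4H-chromen-4-one | O[C@@H]1CN(C)CC[C@@H]1c1c(O)cc(O)c2c(=O)cc(C)oc12 | intermediate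
20 | 3,4-dimethoxybenzoyl chloride | COc1ccc(C(Cl)=O)cc1OC | starting material
21 | 5-hydroxy-8-[(3S,4R)-3-hydroxy-1-methylpiperidin-4-yl]-2-methyl-4-oxo-4H-chromen-7-yl 3,4-dimethoxybenzoate | O[C@@H]1CN(C)CC[C@@H]1c1c(OC(=O)c2ccc(OC)c(OC)c2)cc(O)c2c(=O)cc(C)oc12 | intermediate
22 | (3S,4R)-4-[7-(3,4-dimethoxybenzoyloxy)-5-hydroxy-2-methyl-4-oxo-4H-chromen-8-yl]-1-methylpiperidin-3-yl 3,4-dimethoxybenzoate | COc1ccc(C(=O)O[C@@H]2CN(C)CC[C@@H]2c2c(OC(=O)c3ccc(OC)c(OC)c3)cc(O)c3c(=O)cc(C)oc23)cc1OC | intermediate
23 | chrotacumine D, (3S,4R)-4-(5,7-dihydroxy-2-methyl-4-oxo-4H-chromen-8-yl)-1-methylpiperidin-3-yl 3,4-dimethoxybenzoate | COc1ccc(C(=O)O[C@@H]2CN(C)CC[C@@H]2c2c(O)cc(O)c3c(=O)cc(C)oc23)cc1OC | target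

**Step count and risks**

Total steps: 12. Longest linear sequence: 12 steps, from 1 to 23; all other building blocks are commercial.

Steps most likely to fail:

1. Step 3. The donor-substituted, doubly ortho-hindered azadiene may take up the alpha-alkoxy enolate too slowly. Ketene dimerisation or 1,2-addition to C=N (beta-lactam formation) could then take over, or the cis and enantiofacial control could erode. The fallback sets out from 1 and returns at 14. Acid-promoted condensation of 1 with 1-methylpiperidin-4-one (HCl in AcOH, 90 °C) should give 1-methyl-4-(2,4,6-trimethoxyphenyl)-1,2,3,6-tetrahydropyridine F1. Hydroboration–oxidation (BH3·THF; then NaOH, H2O2) should give racemic trans-1-methyl-4-(2,4,6-trimethoxyphenyl)piperidin-3-ol F2. Swern oxidation ((COCl)2, DMSO, Et3N, −78 °C) gives 1-methyl-4-(2,4,6-trimethoxyphenyl)piperidin-3-one F3. Reduction with NaBH4 from the face opposite the aryl group should give mainly the racemic cis-alcohol, that is 14 together with its mirror image (3R,4S)-1-methyl-4-(2,4,6-trimethoxyphenyl)piperidin-3-ol F4. Crystallisation of the salt with one enantiomer of O,O'-dibenzoyltartaric acid then separates 14, which re-enters at step 8.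

2. Step 4. Electron transfer may go to the alpha-benzyloxy carbonyl unit, with loss of the C3 oxygen, or the activated lactam may open at work-up before the N–S bond is cleaved. The fallback sets out from 10 and returns at 13; it keeps the sulfonyl group until the carbonyl is gone. Hydrogenation over Pd on carbon in EtOAc with a trace of pyridine should saturate C5=C6 and keep the benzyl ether, giving (3S,4R)-3-(benzyloxy)-1-(4-methylbenzenesulfonyl)-4-(2,4,6-trimethoxyphenyl)piperidin-2-one F5. iBu2AlH at −78 °C should stop at the N-sulfonyl hemiaminal (3S,4R)-3-(benzyloxy)-1-(4-methylbenzenesulfonyl)-4-(2,4,6-trimethoxyphenyl)piperidin-2-ol F6. Et3SiH with BF3·OEt2 removes the hydroxyl through the N-sulfonyliminium ion to give (3S,4R)-3-(benzyloxy)-1-(4-methylbenzenesulfonyl)-4-(2,4,6-trimethoxyphenyl)piperidine F7. Lithium naphthalenide (LiC10H8) in THF at −30 °C should cleave both the sulfonamide and the benzyl ether to give 13.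

3. Step 12. Acylation of the crowded C3' hydroxyl may be too slow, so that forcing conditions pile acyl groups onto the phenols, and the methanolysis may then fail to discriminate, with loss of the C3' ester alongside the aryl esters. The fallback sets out from 19 and returns at 23; it masks both phenols as silyl ethers, so that the acylation can be forced and the unmasking is no longer an ester cleavage. tert-Butyldimethylsilyl chloride with imidazole in DMF should silylate the two phenols ahead of the hindered secondary alcohol, giving 5,7-bis(tert-butyldimethylsilyloxy)-8-[(3S,4R)-3-hydroxy-1-methylpiperidin-4-yl]-2-methyl-4H-chromen-4-one F8. Acylation of the remaining alcohol with 20 (pyridine, 4-(dimethylamino)pyridine, CH2Cl2, 40 °C) gives (3S,4R)-4-[5,7-bis(tert-butyldimethylsilyloxy)-2-methyl-4-oxo-4H-chromen-8-yl]-1-methylpiperidin-3-yl 3,4-dimethoxybenzoate F9. HF·pyridine in THF at 0 °C removes both aryl silyl ethers without touching the ester and gives 23.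

**Further compounds**

F1 | step 3 | 1-methyl-4-(2,4,6-trimethoxyphenyl)-1,2,3,6-tetrahydropyridine | CN1CCC(=CC1)c1c(OC)cc(OC)cc1OC
F2 | step 3 | rac-(3R,4R)-1-methyl-4-(2,4,6-trimethoxyphenyl)piperidin-3-ol (trans racemate, one enantiomer drawn) | O[C@H]1CN(C)CC[C@@H]1c1c(OC)cc(OC)cc1OC
F3 | step 3 | 1-methyl-4-(2,4,6-trimethoxyphenyl)piperidin-3-one (racemic) | CN1CCC(C(=O)C1)c1c(OC)cc(OC)cc1OC
F4 | step 3 | (3R,4S)-1-methyl-4-(2,4,6-trimethoxyphenyl)piperidin-3-ol | O[C@H]1CN(C)CC[C@H]1c1c(OC)cc(OC)cc1OC
F5 | step 4 | (3S,4R)-3-(benzyloxy)-1-(4-methylbenzenesulfonyl)-4-(2,4,6-trimethoxyphenyl)piperidin-2-one | c1ccccc1CO[C@@H]1C(=O)N(S(=O)(=O)c2ccc(C)cc2)CC[C@@H]1c1c(OC)cc(OC)cc1OC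
F6 | step 4 | (3S,4R)-3-(benzyloxy)-1-(4-methylbenzenesulfonyl)-4-(2,4,6-trimethoxyphenyl)piperidin-2-ol (both C2 epimers) | c1ccccc1CO[C@@H]1C(O)N(S(=O)(=O)c2ccc(C)cc2)CC[C@@H]1c1c(OC)cc(OC)cc1OC
F7 | step 4 | (3S,4R)-3-(benzyloxy)-1-(4-methylbenzenesulfonyl)-4-(2,4,6-trimethoxyphenyl)piperidine | c1ccccc1CO[C@@H]1CN(S(=O)(=O)c2ccc(C)cc2)CC[C@@H]1c1c(OC)cc(OC)cc1OC
F8 | step 12 | 5,7-bis(tert-butyldimethylsilyloxy)-8-[(3S,4R)-3-hydroxy-1-methylpiperidin-4-yl]-2-methyl-4H-chromen-4-one | O[C@@H]1CN(C)CC[C@@H]1c1c(O[Si](C)(C)C(C)(C)C)cc(O[Si](C)(C)C(C)(C)C)c2c(=O)cc(C)oc12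
F9 | step 12 | (3S,4R)-4-[5,7-bis(tert-butyldimethylsilyloxy)-2-methyl-4-oxo-4H-chromen-8-yl]-1-methylpiperidin-3-yl 3,4-dimethoxybenzoate | COc1ccc(C(=O)O[C@@H]2CN(C)CC[C@@H]2c2c(O[Si](C)(C)C(C)(C)C)cc(O[Si](C)(C)C(C)(C)C)c3c(=O)cc(C)oc23)cc1OC
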